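The synthesis rests on cutting ring C at O1–C2 and C3–C4. O1 and C4 sit on adjacent carbons (C8a, C4a) of ring A, so they trace back to the OH and CHO of a salicylaldehyde. C2 and C3 are the β- and α-carbons of the cinnamaldehyde that carries ring B. One amine-catalysed iminium–enamine domino reaction forms both bonds, closes the pyran and fixes C2, the only stereocentre. Its precursors are unprotected 2-hydroxy-3,4-dimethoxybenzaldehyde and (E)-3,4,5-trimethoxycinnamaldehyde, the latter one Wittig step from the benzaldehyde. The surplus formyl carbon left on C3 is then excised with rhodium, and C3=C4 is saturated with diimide, which leaves the benzylic C2–O1 bond alone.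

Key step: step 2

Assumption: the sense of induction is assigned from the accepted face-shielding model of (S)-diarylprolinol silyl ethers with β-aryl enals; it is to be confirmed by chiral HPLC against the racemate and by the rotation of the final flavan, and the equally available (R)-catalyst would be used if the opposite sense were found.

Step 1
Reactants: 1 3,4,5-trimethoxybenzaldehyde
Product: 2 (E)-3-(3,4,5-trimethoxyphenyl)prop-2-enal
Conditions: Ph3P=CHCHO (1.05 equiv), toluene, 80 °C
Reagents that add atoms: (triphenylphosphoranylidene)acetaldehyde, O=CC=P(c1ccccc1)(c1ccccc1)c1ccccc1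
Why: Wittig olefination with a formyl-stabilised ylide proceeds reversibly through the trans-oxaphosphetane, so the (E)-enal should dominate, and holding the ylide near one equivalent limits a second homologation of 2 to the dienal.

Step 2
Reactants: 2 (E)-3-(3,4,5-trimethoxyphenyl)prop-2-enal (1.2 equiv); 3 2-hydroxy-3,4-dimethoxybenzaldehyde
Product: 5 (R)-7,8-dimethoxy-2-(3,4,5-trimethoxyphenyl)-2H-chromene-3-carbaldehyde, via aldol adduct 4 (not isolated)
Conditions: (S)-2-[diphenyl(trimethylsilyloxy)methyl]pyrrolidine (20 mol %), 2-nitrobenzoic acid (20 mol %), 4 Å MS, toluene, rt, dark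
Reagents that add atoms: none
Why: The amine condenses with 2 to an (E)-configured, s-trans iminium ion, the phenol oxygen of 3 adds to its β-carbon (O1–C2), the enamine so unmasked attacks the ortho aldehyde carbon (C3–C4) to give 4 in catalyst-bound form, and loss of water plus hydrolysis returns the amine. This is the known diarylprolinol silyl ether catalysed domino oxa-Michael/aldol condensation of salicylaldehydes with β-aryl enals (iminium, then enamine activation). Ring C closes in a 6-(enolexo)-exo-trig aldol step, with the carbonyl oxygen outside the forming six-membered ring. C2 is controlled by the catalyst: the C(Ph)2OSiMe3 arm of the (S)-pyrrolidine covers the Re face of the β-carbon, so oxygen arrives on the Si face and gives (R)-5, which has the spatial arrangement of the (2S)-flavan. The step needs 1,4- rather than 1,2-addition, cross- rather than self-condensation and an irreversible exit from the reversible O-addition; these are secured because 3 has no α-hydrogen and 2 no γ-hydrogen (no competing enamine or dienamine), because OH and CHO are ortho in 3 so that the aldol is intramolecular, and because dehydration to the aryl-conjugated enal does not revert. The acid co-catalyst should speed iminium formation and turnover for these two electron-rich partners, and the sieves take up the water released.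

Step 3
Reactants: 5 (R)-7,8-dimethoxy-2-(3,4,5-trimethoxyphenyl)-2H-chromene-3-carbaldehyde
Product: 6 (S)-7,8-dimethoxy-2-(3,4,5-trimethoxyphenyl)-2H-chromene
Conditions: RhCl(PPh3)3 (1.1 equiv), degassed toluene, 110 °C, Ar, dark; chromatography on Et3N-deactivated silica
Reagents that add atoms: none
Why: Tsuji–Wilkinson decarbonylation, in which monovalent rhodium inserts into the formyl C–H bond, the acyl hydride of trivalent rhodium extrudes CO to a C3-vinyl hydride and reductive elimination forms C3–H with the double bond held at C3=C4, so C2 is never engaged and keeps its arrangement (the descriptor turns from R to S only because C3 without its formyl group ranks below the aryl group).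

Step 4
Reactants: 6 (S)-7,8-dimethoxy-2-(3,4,5-trimethoxyphenyl)-2H-chromene
Product: 7 (2S)-7,8-dimethoxy-2-(3,4,5-trimethoxyphenyl)chromane, i.e. (2S)-7,8,3',4',5'-pentamethoxyflavan
Conditions: 2-nitrobenzenesulfonohydrazide (NBSH, excess, in portions), Et3N, CH2Cl2, rt, dark
Reagents that add atoms: none
Why: Diimide reduction, in which HN=NH released from the sulfonylhydrazide at room temperature delivers two hydrogens to the cis-disubstituted C3=C4 bond through a concerted six-centre transition state, a metal-free and buffered process that should spare the allylic and benzylic C2–O1 bond, the arenes and the C2 configuration.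

Compound list
1 | 3,4,5-trimethoxybenzaldehyde | O=Cc1cc(OC)c(OC)c(OC)c1 | starting material
2 | (E)-3-(3,4,5-trimethoxyphenyl)prop-2-enal | COc1cc(/C=C/C=O)cc(OC)c1OC | intermediate
3 | 2-hydroxy-3,4-dimethoxybenzaldehyde | COc1ccc(C=O)c(O)c1OC | starting material
4 | (2S)-4-hydroxy-7,8-dimethoxy-2-(3,4,5-trimethoxyphenyl)chromane-3-carbaldehyde (aldol adduct, drawn free of catalyst; C3 and C4 left open, both are erased on dehydration) | COc1cc([C@@H]2C(C=O)C(O)c3ccc(OC)c(OC)c3O2)cc(OC)c1OC | intermediate
5 | (R)-7,8-dimethoxy-2-(3,4,5-trimethoxyphenyl)-2H-chromene-3-carbaldehyde | COc1cc([C@@H]2C(C=O)=Cc3ccc(OC)c(OC)c3O2)cc(OC)c1OC | intermediate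
6 | (S)-7,8-dimethoxy-2-(3,4,5-trimethoxyphenyl)-2H-chromene | COc1cc([C@@H]2C=Cc3ccc(OC)c(OC)c3O2)cc(OC)c1OC | intermediate
7 | (2S)-7,8,3',4',5'-pentamethoxyflavan | COc1cc([C@@H]2CCc3ccc(OC)c(OC)c3O2)cc(OC)c1OC | target

Total step count: 4. Longest linear sequence: 4 steps (1 → 2 → 5 → 6 → 7).

Steps most likely to fail

Step 2. Slow turnover is the main concern.
- The iminium ion of an electron-rich cinnamaldehyde is a weak acceptor, and the aldehyde of 3 is deactivated by its para methoxy group.
- The reversible O-addition and a non-selective background closure could therefore erode facial selectivity. Crystallisation of 5 may not make up the shortfall.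
- The fallback sets C2 by ketone reduction instead of conjugate addition. It sets out from 3 and comes back at 7.
- Claisen–Schmidt condensation of 3 with commercial 3',4',5'-trimethoxyacetophenone (KOH, EtOH, rt) should give (E)-3-(2-hydroxy-3,4-dimethoxyphenyl)-1-(3,4,5-trimethoxyphenyl)prop-2-en-1-one F1.
- Saturation of the enone double bond (H2, Pd/C, EtOAc, stopped after one equivalent) gives 3-(2-hydroxy-3,4-dimethoxyphenyl)-1-(3,4,5-trimethoxyphenyl)propan-1-one F2.
- Asymmetric transfer hydrogenation with RuCl(p-cymene)[(R,R)-TsDPEN] in HCO2H/Et3N gives 6-[(3R)-3-hydroxy-3-(3,4,5-trimethoxyphenyl)propyl]-2,3-dimethoxyphenol F3.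
- Intramolecular Mitsunobu etherification (PPh3, DIAD, THF, 0 °C) closes O1–C2 with inversion to 7.

Step 3. CO extrusion from an enal needs heat, and three things could go wrong at that temperature.
- Thermal 6π ring opening and reclosure of the 2H-chromene could lower the enantiomeric purity.
- Rhodium hydride-mediated migration of the double bond towards C2 could erase the stereocentre.
- The reaction could stall at the acyl stage.
- The fallback removes the carbon as CO2 by a radical chain at ambient temperature, after the double bond is gone. It sets out from 5 and comes back at 7.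
- Pinnick oxidation (NaClO2, NaH2PO4, 2-methyl-2-butene, t-BuOH/H2O) gives (R)-7,8-dimethoxy-2-(3,4,5-trimethoxyphenyl)-2H-chromene-3-carboxylic acid F4.
- Hydrogenation (H2, Pd/C, EtOAc, stopped after one equivalent) gives (2S)-7,8-dimethoxy-2-(3,4,5-trimethoxyphenyl)chromane-3-carboxylic acid F5, whose C3 configuration is irrelevant.
- Coupling with 1-hydroxypyridine-2(1H)-thione (DCC, CH2Cl2, 0 °C, dark) gives the 2-thioxopyridin-1(2H)-yl (2S)-7,8-dimethoxy-2-(3,4,5-trimethoxyphenyl)chromane-3-carboxylate F6.
- F6 is irradiated with visible light in the presence of t-BuSH (Barton reductive decarboxylation). Fast hydrogen transfer from the thiol to the C3 radical should outrun C2–O1 scission and deliver 7.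

Step 4. Disproportionation of diimide may outrun the reduction of a conjugated, electron-rich cis-alkene. Incomplete saturation would leave starting alkene that is hard to separate from the product.
- The fallback replaces the pericyclic hydrogen transfer by homogeneous metal-catalysed hydrogenation. It sets out from 6 and comes back at 7.
- The conditions are catalytic RhCl(PPh3)3 under H2 (1 atm) in toluene/EtOH at rt. These add hydrogen through a rhodium dihydride without the benzylic C–O hydrogenolysis typical of heterogeneous palladium.
- This fallback makes no new compound (F0).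

Further compounds
F1 | step 2 | (E)-3-(2-hydroxy-3,4-dimethoxyphenyl)-1-(3,4,5-trimethoxyphenyl)prop-2-en-1-one | COc1cc(C(=O)/C=C/c2ccc(OC)c(OC)c2O)cc(OC)c1OC
F2 | step 2 | 3-(2-hydroxy-3,4-dimethoxyphenyl)-1-(3,4,5-trimethoxyphenyl)propan-1-one | COc1cc(C(=O)CCc2ccc(OC)c(OC)c2O)cc(OC)c1OC
F3 | step 2 | 6-[(3R)-3-hydroxy-3-(3,4,5-trimethoxyphenyl)propyl]-2,3-dimethoxyphenol | COc1cc([C@H](O)CCc2ccc(OC)c(OC)c2O)cc(OC)c1OC
F4 | step 3 | (R)-7,8-dimethoxy-2-(3,4,5-trimethoxyphenyl)-2H-chromene-3-carboxylic acid | COc1cc([C@@H]2C(C(=O)O)=Cc3ccc(OC)c(OC)c3O2)cc(OC)c1OC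
F5 | step 3 | (2S)-7,8-dimethoxy-2-(3,4,5-trimethoxyphenyl)chromane-3-carboxylic acid (C3 left open) | COc1cc([C@@H]2C(C(=O)O)Cc3ccc(OC)c(OC)c3O2)cc(OC)c1OC
F6 | step 3 | 2-thioxopyridin-1(2H)-yl (2S)-7,8-dimethoxy-2-(3,4,5-trimethoxyphenyl)chromane-3-carboxylate (C3 left open) | COc1cc([C@@H]2C(C(=O)On3ccccc3=S)Cc3ccc(OC)c(OC)c3O2)cc(OC)c1OC
F0 | step 4 | none | none
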